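**Plan**
- Feature: the hemiketal carbon C2 of the benzofuran-3-one ring carries O1, a free OH and the C1'H2 group allylic to C2'=C3'. A C2–OH beside an allylic C1'–H is what is left when a spiro vinyl-oxirane (C2–O–C1') on the furanone ring is opened reductively at C1'.
- Retrosynthesis: the phenol is masked as its allyl ether and the C1'–H bond is exchanged for the C1'–O bond of oxirane 8. Both oxirane C–O bonds (C2–O, C1'–O) are then cut to the Z-dienone 7, and C2=C1' is cut (aldol) into ketone 3 and farnesal 5.
- Forward: the benzofuranone bicycle is bought and O-allylated, the C15 chain is joined at C2 by aldol condensation, and the only new ring, the oxirane, is closed by asymmetric nucleophilic epoxidation. Zerovalent palladium with a tin hydride then cleaves C1'–O and the allyl ether in one flask.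
- Stereochemistry: C2 (R) is set in the epoxidation by a chiral lanthanum–BINOL peroxide and is kept because only the C1'–O bond is broken afterwards. The (2'E,6'E) alkenes come unchanged from farnesol, and the C1' centre of 8 is erased.

Key step: step 4

Numbering: furanone atoms are O1, C2, C3(=O); chain carbons are C1' (on C2) to C12'.
Assumption: the C2 hemiketal of 10 can equilibrate through the open 1-(2-hydroxyaryl)-1,2-dione under base. It is assumed to hold its configuration under the weakly acidic, cold, aprotic conditions chosen for its release and isolation.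

**Step 1**
Reactants: 1 6-hydroxybenzofuran-3(2H)-one; 2 allyl bromide
Product: 3 6-(allyloxy)benzofuran-3(2H)-one
Conditions: K2CO3 (1.1 equiv), DMF, 0 °C to rt
Reagents that add atoms: none
Why: Williamson ether synthesis; the 6-OH is a vinylogous acid through the para C3 carbonyl and far more acidic than C2–H, so one equivalent of K2CO3 forms only the phenoxide, which displaces bromide from 2 (SN2) at oxygen.

**Step 2**
Reactants: 4 (2E,6E)-farnesol
Product: 5 (2E,6E)-farnesal
Conditions: activated MnO2 (excess), hexane, rt
Reagents that add atoms: none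
Why: Allylic alcohol oxidation on MnO2 is selective for the activated carbinol, stops at the aldehyde and is neutral, so the 2E geometry and the other alkenes should be untouched.

**Step 3**
Reactants: 3 6-(allyloxy)benzofuran-3(2H)-one; 5 (2E,6E)-farnesal
Product: 7 (Z)-6-(allyloxy)-2-[(2E,6E)-3,7,11-trimethyldodeca-2,6,10-trien-1-ylidene]benzofuran-3(2H)-one, via aldol adduct 6 (not isolated)
Conditions: neutral Al2O3, CH2Cl2, rt, dark
Reagents that add atoms: none
Why: Crossed aldol condensation of the Claisen–Schmidt type as used for aurones; the readily enolised C2 methylene of 3 adds 1,2 to 5 (conjugate addition is blocked by the disubstituted β-carbon of the enal) and aldol 6 dehydrates by E1cB to the dienone, the Z isomer (C2' syn to O1) being favoured kinetically and thermodynamically.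

**Step 4**
Reactants: 7 (Z)-6-(allyloxy)-2-[(2E,6E)-3,7,11-trimethyldodeca-2,6,10-trien-1-ylidene]benzofuran-3(2H)-one
Product: 8 (2R,3'R)-6-(allyloxy)-3'-[(1E,5E)-2,6,10-trimethylundeca-1,5,9-trien-1-yl]-3H-spiro[benzofuran-2,2'-oxiran]-3-one (oxirane carbon 3' of this name is chain carbon C1')
Conditions: La(O-i-Pr)3 (10 mol %), (R)-BINOL (10 mol %), Ph3As=O (10 mol %), tert-butyl hydroperoxide (1.5 equiv, decane solution), 4 Å molecular sieves, THF, rt
Reagents that add atoms: tert-butyl hydroperoxide, CC(C)(C)OO
Why: The lanthanum-bound tert-butylperoxide adds 1,4 to the s-cis enone (C3=O, C2=C1') at C1', and the resulting lanthanum enolate attacks the proximal peroxide oxygen through C2 with loss of tert-butoxide, so the C1'–O and C2–O bonds form in that order and the spiro-oxirane closes in a 3-exo-tet mode. The closest known reaction type is the catalytic asymmetric Weitz–Scheffer epoxidation of E-enones, arylidene cycloalkanones and conjugated dienones by lanthanide–BINOL peroxides. C1' is controlled by the chiral complex, which is expected to present the peroxide to the C1'-Re/C2-Si face with the (R)-ligand (the sense known for acyclic E-enones; it has to be confirmed, and (S)-BINOL is used if it is reversed). C2 is controlled by the ring closure, which should be faster than rotation about C2–C1' and therefore places oxygen on the same face, giving the cis (2R,3'R) oxirane. The step needs site selectivity for C2=C1' over the three trisubstituted alkenes and the allyl group, which the nucleophilic oxidant secures, and 1,4- over 1,6-addition, which the two carbon substituents on C3' secure. A trans diastereomer from rotation before closure would carry the opposite C2 configuration and is to be removed at this stage (base-washed silica, since 8 is acid-labile), because C1' is erased in step 5.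

**Step 5**
Reactants: 8 (2R,3'R)-6-(allyloxy)-3'-[(1E,5E)-2,6,10-trimethylundeca-1,5,9-trien-1-yl]-3H-spiro[benzofuran-2,2'-oxiran]-3-one
Product: 10 (R)-2,6-dihydroxy-2-[(2E,6E)-3,7,11-trimethyldodeca-2,6,10-trien-1-yl]benzofuran-3(2H)-one, via O-allyl hemiketal 9 (not isolated)
Conditions: Pd(PPh3)4 (5 mol %), Bu3SnH (2.5 equiv, slow addition), AcOH (3 equiv), CH2Cl2, 0 °C to rt
Reagents that add atoms: none
Why: Palladium-catalysed allylic hydrogenolysis (Tsuji–Trost ionisation, then hydrostannolysis): zerovalent palladium ionises the allylic C1'–O bond of the alkenyl oxirane while AcOH protonates the departing C2 oxygen, and the allylpalladium hydride formed from Bu3SnH couples at the less substituted terminus C1' (the usual sense for tin hydride, whereas formate with PBu3 favours the more substituted terminus, here C3'), which keeps the 2'E alkene and the C2–O bond and hence the C2 configuration; the same system then cleaves the aryl allyl ether of 9.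

**Compound list**
1 | 6-hydroxybenzofuran-3(2H)-one | O=C1COc2cc(O)ccc21 | starting material
2 | allyl bromide | C=CCBr | starting material
3 | 6-(allyloxy)benzofuran-3(2H)-one | O=C1COc2cc(OCC=C)ccc21 | intermediate
4 | (2E,6E)-farnesol | CC(C)=CCC/C(C)=C/CC/C(C)=C/CO | starting material
5 | (2E,6E)-farnesal | CC(C)=CCC/C(C)=C/CC/C(C)=C/C=O | intermediate
6 | 6-(allyloxy)-2-[(2E,6E)-1-hydroxy-3,7,11-trimethyldodeca-2,6,10-trien-1-yl]benzofuran-3(2H)-one (aldol adduct, diastereomer mixture) | CC(C)=CCC/C(C)=C/CC/C(C)=C/C(O)C1Oc2cc(OCC=C)ccc2C1=O | intermediate (not isolated)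
7 | (Z)-6-(allyloxy)-2-[(2E,6E)-3,7,11-trimethyldodeca-2,6,10-trien-1-ylidene]benzofuran-3(2H)-one | CC(C)=CCC/C(C)=C/CC/C(C)=C/C=C1\Oc2cc(OCC=C)ccc2C1=O | intermediate
8 | (2R,3'R)-6-(allyloxy)-3'-[(1E,5E)-2,6,10-trimethylundeca-1,5,9-trien-1-yl]-3H-spiro[benzofuran-2,2'-oxiran]-3-one | CC(C)=CCC/C(C)=C/CC/C(C)=C/[C@H]1O[C@@]12Oc3cc(OCC=C)ccc3C2=O | intermediate
9 | (R)-6-(allyloxy)-2-hydroxy-2-[(2E,6E)-3,7,11-trimethyldodeca-2,6,10-trien-1-yl]benzofuran-3(2H)-one | CC(C)=CCC/C(C)=C/CC/C(C)=C/C[C@@]1(O)Oc2cc(OCC=C)ccc2C1=O | intermediate (not isolated)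
10 | (R)-2,6-dihydroxy-2-[(2E,6E)-3,7,11-trimethyldodeca-2,6,10-trien-1-yl]benzofuran-3(2H)-one | CC(C)=CCC/C(C)=C/CC/C(C)=C/C[C@@]1(O)Oc2cc(O)ccc2C1=O | target

Total step count: 5
Longest linear sequence: 4 steps (1 → 3 → 7 → 8 → 10; the farnesol branch 4 → 5 → 7 → 8 → 10 is equally long)

**Steps most likely to fail**

1. Step 5.
   - Risk: hydride may be delivered to the tertiary terminus C3' instead of C1'. The allylpalladium may drift in geometry. The transient C2 oxyanion may open to the achiral 1,2-diketone phenoxide before it is protonated, with loss of the C2 configuration.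
   - Fallback: it leaves the oxirane manifold and installs the C1' hydrogens before the C2 oxygen. It sets out from 7. Conjugate (1,4) reduction of the exocyclic enone with [(Ph3P)CuH]6 in wet toluene should give racemic 6-(allyloxy)-2-[(2E,6E)-3,7,11-trimethyldodeca-2,6,10-trien-1-yl]benzofuran-3(2H)-one F1; 1,6-delivery is blocked by the disubstituted C3'. The enol of F1 is then oxygenated at C2 with excess nitrosobenzene under a chiral BINOL-derived phosphoric acid (enol catalysis of α-branched cyclic ketones). The O-bound nitroso-aldol adduct, (S)-6-(allyloxy)-2-[(phenylamino)oxy]-2-[(2E,6E)-3,7,11-trimethyldodeca-2,6,10-trien-1-yl]benzofuran-3(2H)-one F2, is cleaved in the flask by the excess nitrosobenzene. The acid enantiomer is chosen to give the (R) hemiketal. The sequence is non-basic throughout, so the hemiketal never exists as its oxyanion. It comes back to the route at 9, which is deallylated to 10 with Pd(PPh3)4, Bu3SnH and AcOH as in step 5.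

2. Step 4.
   - Risk: facial selectivity may be poor or reversed on a cyclic, Z-configured, α-oxygenated dienone. Bond rotation may precede ring closure. Turnover may be slow because the 6-alkoxy group makes the ketone a vinylogous ester.
   - Fallback: resolution replaces asymmetric catalysis. It sets out from 7. Racemic Weitz–Scheffer epoxidation with tert-butyl hydroperoxide and DBU in CH2Cl2 at 0 °C should give racemic cis 6-(allyloxy)-3'-[(1E,5E)-2,6,10-trimethylundeca-1,5,9-trien-1-yl]-3H-spiro[benzofuran-2,2'-oxiran]-3-one F3. The enantiomers are separated by preparative HPLC on a polysaccharide chiral stationary phase; the oxirane is configurationally stable, so the separation is durable. The (2R,3'R) enantiomer is 8, where the route is rejoined.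

3. Step 3.
   - Risk: the 2'E geometry may erode through dienolate formation on the alumina surface. Any E-enone isomer may undergo oxa-6π electrocyclisation to a 2H-pyrano[3,2-b]benzofuran. Farnesal may self-condense.
   - Fallback: a directed, stepwise aldol–elimination under kinetic control. It sets out from 3 and 5. The lithium enolate of 3 (LiN(SiMe3)2, THF, −78 °C) is added to 5 at −78 °C to give aldol 6, here isolated. Acetylation (Ac2O, Et3N, DMAP, 0 °C) gives 1-[6-(allyloxy)-3-oxo-2,3-dihydrobenzofuran-2-yl]-(2E,6E)-3,7,11-trimethyldodeca-2,6,10-trien-1-yl acetate F4. E1cB elimination with DBU at 0 °C then returns to the route at 7.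

**Further compounds**
F1 | step 5 | 6-(allyloxy)-2-[(2E,6E)-3,7,11-trimethyldodeca-2,6,10-trien-1-yl]benzofuran-3(2H)-one (racemic) | CC(C)=CCC/C(C)=C/CC/C(C)=C/CC1Oc2cc(OCC=C)ccc2C1=O
F2 | step 5 | (S)-6-(allyloxy)-2-[(phenylamino)oxy]-2-[(2E,6E)-3,7,11-trimethyldodeca-2,6,10-trien-1-yl]benzofuran-3(2H)-one | CC(C)=CCC/C(C)=C/CC/C(C)=C/C[C@@]1(ONc2ccccc2)Oc3cc(OCC=C)ccc3C1=O
F3 | step 4 | racemic cis 6-(allyloxy)-3'-[(1E,5E)-2,6,10-trimethylundeca-1,5,9-trien-1-yl]-3H-spiro[benzofuran-2,2'-oxiran]-3-one | CC(C)=CCC/C(C)=C/CC/C(C)=C/C1OC12Oc3cc(OCC=C)ccc3C2=O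
F4 | step 3 | 1-[6-(allyloxy)-3-oxo-2,3-dihydrobenzofuran-2-yl]-(2E,6E)-3,7,11-trimethyldodeca-2,6,10-trien-1-yl acetate (diastereomer mixture) | CC(C)=CCC/C(C)=C/CC/C(C)=C/C(OC(C)=O)C1Oc2cc(OCC=C)ccc2C1=O
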